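The route rests on disconnecting C7–C11 of the trans-fused α-methylene-γ-lactone (germacranolide numbering: carbocycle C1–C10; lactone O6–C12(=O)–C11(=C13)–C7). C7, the ring-fusion carbon, lies between the oxygen-bearing carbons C6 and C8, so a C7–C8 trans-epoxide can stand in for it: in an acyclic 7,8-epoxy alcohol carrying a diethylphosphonoacetate on O6 and a PMB ether on O9, the phosphonate carbanion opens the epoxide at C7 (5-exo, inversion) and formaldehyde, added to the same flask, completes the methylene lactone. One operation thus forms C7–C11, closes the lactone, fixes C7 and frees O8 alone for acylation. The ten-membered ring is closed last by metathesis at C1=C10.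

Key step: step 13

Remark on numbering: all intermediates carry the germacranolide locants of the target (C14 on C10, C15 on C4); C1′ and C10′ are the extra olefinic CH2 carbons on C1 and C10 that leave in step 18.

Assumption: the zinc–ProPhenol alkynylation is taken to add to the Re face of an enal with the (R,R)-ligand and to the Si face with the (S,S)-ligand; if the sense is the reverse, the ligands of steps 7 and 9 are exchanged.

Step 1
Reactants: 1 but-2-yne-1,4-diol
Product: 2 4-[(tert-butyldimethylsilyl)oxy]but-2-yn-1-ol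
Conditions: NaH (1.0 equiv), THF, 0 °C; then t-BuMe2SiCl (1.0 equiv), 0 °C to rt
Reagents that add atoms: tert-butyldimethylsilyl chloride, CC(C)(C)[Si](C)(C)Cl
Why: O-silylation of the symmetrical diol through its sparingly soluble monosodium alkoxide should stop after one hydroxyl and so tells the future C6 oxygen from O15.

Step 2
Reactants: 2 4-[(tert-butyldimethylsilyl)oxy]but-2-yn-1-ol
Product: 4 (2Z)-4-[(tert-butyldimethylsilyl)oxy]-3-iodobut-2-en-1-ol, via cyclic vinylalanate 3 (not isolated)
Conditions: NaAlH2(OCH2CH2OMe)2 (1.5 equiv), THF, 0 °C; EtOAc; then I2, −78 °C to 0 °C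
Reagents that add atoms: iodine, II
Why: Hydroxyl-directed trans-hydroalumination of the propargylic alcohol puts aluminium on C4 cis to the carbinol carbon in a five-membered alanate, and iodinolysis with retention should give the Z-iodoalkene (hydroalumination–iodination of a 2-alkyn-1-ol).

Step 3
Reactants: 4 (2Z)-4-[(tert-butyldimethylsilyl)oxy]-3-iodobut-2-en-1-ol, 5 but-3-en-1-ylzinc bromide
Product: 6 (2E)-3-{[(tert-butyldimethylsilyl)oxy]methyl}hepta-2,6-dien-1-ol
Conditions: 5 (2.5 equiv), Pd(PPh3)4 (5 mol%), THF, 50 °C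
Reagents that add atoms: none
Why: Negishi coupling of the alkenyl iodide with the primary alkylzinc reagent proceeds with retention of olefin geometry, so C3 should end cis to C6 and C15 trans to it.

Step 4
Reactants: 6 (2E)-3-{[(tert-butyldimethylsilyl)oxy]methyl}hepta-2,6-dien-1-ol
Product: 7 (2E)-3-{[(tert-butyldimethylsilyl)oxy]methyl}hepta-2,6-dienal
Conditions: MnO2 (activated, 15 equiv), CH2Cl2, rt
Reagents that add atoms: none
Why: Heterogeneous MnO2 oxidation is selective for the allylic alcohol and should leave the geometry of the trisubstituted olefin untouched.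

Step 5
Reactants: 8 3,3-diethoxyprop-1-ene
Product: 10 2-bromo-3,3-diethoxyprop-1-ene, via dibromide 9 (not isolated)
Conditions: Br2, K2CO3 (solid), CH2Cl2, −30 °C; solvent exchange; KOt-Bu (1.1 equiv), THF, 0 °C
Reagents that add atoms: bromine, BrBr
Why: Bromine addition to the vinyl group followed by E2 loss of HBr through the acidified C2–H should give the 2-bromoalkene (bromination–dehydrobromination).

Step 6
Reactants: 10 2-bromo-3,3-diethoxyprop-1-ene
Product: 12 2-(diethoxymethyl)prop-2-enal, via vinyllithium 11 (not isolated)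
Conditions: t-BuLi (2.0 equiv), Et2O, −78 °C; DMF, −78 °C to 0 °C; H2O
Reagents that add atoms: N,N-dimethylformamide, CN(C)C=O
Why: Bromine–lithium exchange gives the α-lithioacrolein acetal, whose formylation with DMF (Bouveault aldehyde synthesis) should give the C9 aldehyde with C14 already masked as its acetal.

Step 7
Reactants: 12 2-(diethoxymethyl)prop-2-enal, 13 ethynyltrimethylsilane
Product: 14 (3S)-4-(diethoxymethyl)-1-(trimethylsilyl)pent-4-en-1-yn-3-ol
Conditions: 13 (3 equiv), Me2Zn (3 equiv), (R,R)-ProPhenol (20 mol%), Ph3P=O (40 mol%), toluene, 4 °C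
Reagents that add atoms: none
Why: The dinuclear zinc–ProPhenol asymmetric alkynylation of an enal delivers the alkynylzinc to the Re face under ligand control and so sets C9.

Step 8
Reactants: 14 (3S)-4-(diethoxymethyl)-1-(trimethylsilyl)pent-4-en-1-yn-3-ol
Product: 16 (3R)-4-(diethoxymethyl)-3-[(4-methoxybenzyl)oxy]pent-4-en-1-yne, via silylated PMB ether 15 (not isolated)
Conditions: NaH, 4-MeOC6H4CH2Cl, Bu4NI (cat.), THF/DMF, 0 °C to rt; then MeOH, K2CO3 (0.2 equiv), rt
Reagents that add atoms: 4-methoxybenzyl chloride, COc1ccc(CCl)cc1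
Why: Williamson etherification followed in the same flask by base-catalysed methanolysis of the C(sp)–Si bond leaves C9 untouched (S becomes R only through the changed CIP ranking) and gives O9 a group that cannot migrate.

Step 9
Reactants: 7 (2E)-3-{[(tert-butyldimethylsilyl)oxy]methyl}hepta-2,6-dienal, 16 (3R)-4-(diethoxymethyl)-3-[(4-methoxybenzyl)oxy]pent-4-en-1-yne
Product: 17 (6R,9R)-enynol
Conditions: 16 (1.5 equiv), Me2Zn (1.6 equiv), (S,S)-ProPhenol (20 mol%), Ph3P=O (40 mol%), toluene, rt; then 7, 4 °C
Reagents that add atoms: none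
Why: The same zinc–ProPhenol alkynylation with the enantiomeric ligand should add the alkynylzinc from 16 to the Si face of enal 7 and set C6 under catalyst control, the remote C9 centre having little say.

Step 10
Reactants: 17 (6R,9R)-enynol
Product: 18 (6S,9R)-bis-allylic alcohol
Conditions: NaAlH2(OCH2CH2OMe)2 (2.0 equiv), THF, 0 °C; aq. KNaC4H4O6
Reagents that add atoms: none
Why: Alkoxide-directed trans-hydroalumination of the propargylic alcohol and protonolysis should give only the E-C7=C8 olefin, with the propargylic PMB ether retained at 0 °C (C6 is unchanged; R becomes S by CIP ranking).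

Step 11
Reactants: 18 (6S,9R)-bis-allylic alcohol
Product: 19 (6R,7R,8R,9S)-epoxy alcohol
Conditions: Ti(OiPr)4 (0.3 equiv), D-(−)-diisopropyl tartrate (0.4 equiv), t-BuOOH (2 equiv), 4 Å MS, CH2Cl2, −20 °C
Reagents that add atoms: tert-butyl hydroperoxide, CC(C)(C)OO
Why: In this Sharpless asymmetric epoxidation the C6 carbinol is the fast-reacting configuration for the D-(−)-tartrate catalyst, so oxygen should go to the C7=C8 face erythro to O6 and set C7 and C8 with catalyst and substrate matched, while the mismatched, cis-substituted C4=C5 olefin and the isolated olefins stay intact.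

Step 12
Reactants: 19 (6R,7R,8R,9S)-epoxy alcohol, 20 (diethoxyphosphoryl)acetic acid
Product: 21 (6R,7R,8R,9S)-epoxy phosphonoacetate
Conditions: DCC, DMAP (0.1 equiv), CH2Cl2, 0 °C to rt
Reagents that add atoms: none
Why: Steglich esterification of the secondary C6 alcohol under neutral conditions should leave the epoxide and the acetal intact.

Step 13
Reactants: 21 (6R,7R,8R,9S)-epoxy phosphonoacetate
Product: 23 (6R,7R,8S,9S)-hydroxy methylene lactone, via sodium phosphonolactone carbanion 22 (not isolated)
Conditions: NaN(SiMe3)2 (1.05 equiv), THF, −78 °C to 40 °C; then (CH2O)n (5 equiv), 0 °C to rt; aq. NH4Cl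
Reagents that add atoms: formaldehyde (from paraformaldehyde), C=O
Why: NaN(SiMe3)2 deprotonates the phosphonoacetate CH2 and the stabilised carbanion C11 opens the epoxide at the proximal carbon C7 from the back side, forming C7–C11 and the γ-lactone; the released C8 alkoxide is protonated at once by the acidic C11–H to give carbanion 22, which then undergoes Horner–Wadsworth–Emmons olefination with formaldehyde to install C13. The closest known reactions are the Stork-type intramolecular opening of epoxides by stabilised carbanions and the telescoped intramolecular Michael addition/Horner–Wadsworth–Emmons methylenation used for α-methylene-γ-butyrolactones, here with the epoxide as the electrophile. The lactone closes in the 5-exo-tet mode, which should be favoured over 6-endo attack at C8 by the collinear trajectory available at C7 and by the branched, oxygenated C9 next to C8. C7 is set by inversion at the epoxide carbon and therefore by the Sharpless epoxide, which makes the lactone trans-fused (H6 and H7 anti), whereas C6, C8 and C9 are carried through unchanged and the C11 centre of 22 is lost in the olefination. The step needs C-alkylation at C7 only and no acyl transfer: one equivalent of base leaves no free alkoxide for translactonisation to the 8,12-olide (which would in any case be the less stable cis-fused lactone), O9 carries a non-migrating PMB ether, and the C14 aldehyde is masked as its acetal so that only formaldehyde is olefinated.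

Step 14
Reactants: 23 (6R,7R,8S,9S)-hydroxy methylene lactone, 24 (2R)-2-methylbutanoic acid
Product: 25 (6R,7S,8S,9S)-O8-[(2R)-2-methylbutanoyl] lactone
Conditions: DCC, DMAP (0.2 equiv), CH2Cl2, 0 °C
Reagents that add atoms: none
Why: Steglich esterification of the only free hydroxyl (O8), run cold with little DMAP, should keep the α-stereocentre of the acid intact.

Step 15
Reactants: 25 (6R,7S,8S,9S)-O8-[(2R)-2-methylbutanoyl] lactone
Product: 26 (6R,7S,8S,9S)-O9-alcohol
Conditions: DDQ (1.5 equiv), CH2Cl2/pH 7 phosphate buffer (10:1), 0 °C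
Reagents that add atoms: none
Why: Oxidative cleavage of the electron-rich PMB ether frees O9 without acid or base, so the acetal, the silyl ether and the neighbouring O8 ester should stay in place.

Step 16
Reactants: 26 (6R,7S,8S,9S)-O9-alcohol
Product: 27 (6R,7S,8S,9S)-O9-acetate
Conditions: Ac2O, pyridine, DMAP (5 mol%), CH2Cl2, 0 °C
Reagents that add atoms: acetic anhydride, CC(=O)OC(C)=O
Why: Acetylation of the C9 alcohol at 0 °C should outrun 1,2-migration of the O8 acyl group.

Step 17
Reactants: 27 (6R,7S,8S,9S)-O9-acetate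
Product: 28 acyclic hydroxy enal
Conditions: HF (48% aq.), MeCN, 0 °C to rt
Reagents that add atoms: water, O
Why: Aqueous HF should remove the primary silyl ether and hydrolyse the diethyl acetal in one operation, which the esters, the lactone and the allylic acetate tolerate.

Step 18
Reactants: 28 acyclic hydroxy enal
Product: 29 target, (1(10)E,4E,6R,7S,8S,9S)-9-acetoxy-15-hydroxy-8-[(2R)-2-methylbutanoyloxy]-14-oxogermacra-1(10),4,11(13)-trien-12,6-olide
Conditions: second-generation Hoveyda–Grubbs catalyst RuCl2(H2IMes)(=CH–C6H4-2-OiPr) (15 mol%), 1,4-benzoquinone (30 mol%), toluene (0.5 mM), 80 °C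
Reagents that add atoms: none
Why: In this ring-closing metathesis the ruthenium alkylidene formed at the terminal C1 olefin should close onto the 2-formyl 1,1-disubstituted olefin (the known cross-metathesis behaviour of methacrolein-type olefins) to give the ring-cis C1=C10 bond, which is also the favoured E-enal, whereas closure onto the lactone methylene would need an eight-membered ring bridging C6 and C11 that the short C2–C5 tether cannot span without severe strain.

Compound list

1 | but-2-yne-1,4-diol | OCC#CCO | starting material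
2 | 4-[(tert-butyldimethylsilyl)oxy]but-2-yn-1-ol | OCC#CCO[Si](C)(C)C(C)(C)C | intermediate
3 | cyclic vinylalanate (sodium salt; aluminium bound to O6 and C4, two 2-methoxyethoxy ligands) | [Na+].COCCO[Al-]1(OCCOC)OCC=C1CO[Si](C)(C)C(C)(C)C | intermediate
4 | (2Z)-4-[(tert-butyldimethylsilyl)oxy]-3-iodobut-2-en-1-ol | OC/C=C(\I)CO[Si](C)(C)C(C)(C)C | intermediate
5 | but-3-en-1-ylzinc bromide | C=CCC[Zn]Br | starting material
6 | (2E)-3-{[(tert-butyldimethylsilyl)oxy]methyl}hepta-2,6-dien-1-ol | OC/C=C(\CCC=C)CO[Si](C)(C)C(C)(C)C | intermediate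
7 | (2E)-3-{[(tert-butyldimethylsilyl)oxy]methyl}hepta-2,6-dienal (C6 aldehyde; C3 cis to C6) | O=C/C=C(\CCC=C)CO[Si](C)(C)C(C)(C)C | intermediate
8 | 3,3-diethoxyprop-1-ene (acrolein diethyl acetal) | C=CC(OCC)OCC | starting material
9 | dibromide (2,3-dibromo-1,1-diethoxypropane, racemic) | BrCC(Br)C(OCC)OCC | intermediate
10 | 2-bromo-3,3-diethoxyprop-1-ene | C=C(Br)C(OCC)OCC | intermediate
11 | vinyllithium ((3,3-diethoxyprop-1-en-2-yl)lithium) | [Li]C(=C)C(OCC)OCC | intermediate
12 | 2-(diethoxymethyl)prop-2-enal | C=C(C=O)C(OCC)OCC | intermediate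
13 | ethynyltrimethylsilane | C#C[Si](C)(C)C | starting material
14 | (3S)-4-(diethoxymethyl)-1-(trimethylsilyl)pent-4-en-1-yn-3-ol | C[Si](C)(C)C#C[C@@H](O)C(=C)C(OCC)OCC | intermediate
15 | silylated PMB ether ((3S)-4-(diethoxymethyl)-3-[(4-methoxybenzyl)oxy]-1-(trimethylsilyl)pent-4-en-1-yne) | C[Si](C)(C)C#C[C@@H](OCc1ccc(OC)cc1)C(=C)C(OCC)OCC | intermediate
16 | (3R)-4-(diethoxymethyl)-3-[(4-methoxybenzyl)oxy]pent-4-en-1-yne | C#C[C@@H](OCc1ccc(OC)cc1)C(=C)C(OCC)OCC | intermediate
17 | (6R,9R)-enynol (4E; C6 alcohol, C7≡C8, O9 PMB ether, C14 diethyl acetal, O15 TBS ether, C1=C1′ and C10=C10′ olefins) | C=CCC/C(CO[Si](C)(C)C(C)(C)C)=C\[C@@H](O)C#C[C@@H](OCc1ccc(OC)cc1)C(=C)C(OCC)OCC | intermediate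
18 | (6S,9R)-bis-allylic alcohol (4E,7E; otherwise as 17) | C=CCC/C(CO[Si](C)(C)C(C)(C)C)=C\[C@@H](O)/C=C/[C@@H](OCc1ccc(OC)cc1)C(=C)C(OCC)OCC | intermediate
19 | (6R,7R,8R,9S)-epoxy alcohol (trans-7,8-epoxide erythro to O6; otherwise as 18) | C=CCC/C(CO[Si](C)(C)C(C)(C)C)=C\[C@@H](O)[C@H]1O[C@@H]1[C@@H](OCc1ccc(OC)cc1)C(=C)C(OCC)OCC | intermediate
20 | (diethoxyphosphoryl)acetic acid | OC(=O)CP(=O)(OCC)OCC | starting material
21 | (6R,7R,8R,9S)-epoxy phosphonoacetate (O6 ester of 19) | C=CCC/C(CO[Si](C)(C)C(C)(C)C)=C\[C@@H](OC(=O)CP(=O)(OCC)OCC)[C@H]1O[C@@H]1[C@@H](OCc1ccc(OC)cc1)C(=C)C(OCC)OCC | intermediate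
22 | sodium phosphonolactone carbanion (trans-fused γ-lactone, C11 carbanion bearing the diethoxyphosphoryl group, O8 free) | [Na+].C=CCC/C(CO[Si](C)(C)C(C)(C)C)=C\[C@H]1OC(=O)[C-](P(=O)(OCC)OCC)[C@@H]1[C@H](O)[C@@H](OCc1ccc(OC)cc1)C(=C)C(OCC)OCC | intermediate
23 | (6R,7R,8S,9S)-hydroxy methylene lactone (trans-fused 6,12-olide with C11=C13, O8 free, O9 PMB ether, C14 acetal, O15 TBS ether) | C=CCC/C(CO[Si](C)(C)C(C)(C)C)=C\[C@H]1OC(=O)C(=C)[C@@H]1[C@H](O)[C@@H](OCc1ccc(OC)cc1)C(=C)C(OCC)OCC | intermediate
24 | (2R)-2-methylbutanoic acid | CC[C@@H](C)C(=O)O | starting material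
25 | (6R,7S,8S,9S)-O8-[(2R)-2-methylbutanoyl] lactone | C=CCC/C(CO[Si](C)(C)C(C)(C)C)=C\[C@H]1OC(=O)C(=C)[C@@H]1[C@H](OC(=O)[C@H](C)CC)[C@@H](OCc1ccc(OC)cc1)C(=C)C(OCC)OCC | intermediate
26 | (6R,7S,8S,9S)-O9-alcohol (25 without the PMB group) | C=CCC/C(CO[Si](C)(C)C(C)(C)C)=C\[C@H]1OC(=O)C(=C)[C@@H]1[C@H](OC(=O)[C@H](C)CC)[C@@H](O)C(=C)C(OCC)OCC | intermediate
27 | (6R,7S,8S,9S)-O9-acetate | C=CCC/C(CO[Si](C)(C)C(C)(C)C)=C\[C@H]1OC(=O)C(=C)[C@@H]1[C@H](OC(=O)[C@H](C)CC)[C@@H](OC(C)=O)C(=C)C(OCC)OCC | intermediate
28 | acyclic hydroxy enal ((6R,7S,8S,9S); free O15 hydroxyl, C14 aldehyde on the C10=C10′ olefin, C1=C1′ vinyl) | C=CCC/C(CO)=C\[C@H]1OC(=O)C(=C)[C@@H]1[C@H](OC(=O)[C@H](C)CC)[C@@H](OC(C)=O)C(=C)C=O | intermediate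
29 | (1(10)E,4E,6R,7S,8S,9S)-9-acetoxy-15-hydroxy-8-[(2R)-2-methylbutanoyloxy]-14-oxogermacra-1(10),4,11(13)-trien-12,6-olide | O=C/C1=C/CC/C(CO)=C\[C@H]2OC(=O)C(=C)[C@@H]2[C@H](OC(=O)[C@H](C)CC)[C@H]1OC(C)=O | target

Total step count: 18. Longest linear sequence: 14 steps (steps 1–4 or 5–8, then 9–18).

Steps most likely to fail

Step 13. The tethered carbanion may not reach the back side of C7, because the ester has to leave its preferred s-trans conformation; non-reaction, 6-endo opening at C8 or base-induced isomerisation of the epoxide could then take over. The fallback sets out from 19 and returns at 23. Epoxy alcohol 19 is treated with [CH2=C(CO2Et)]2CuLi (THF, −78 °C to −20 °C), an α-acrylate anion equivalent; cuprates open trans-2,3-epoxy alcohols preferentially at the carbon next to the carbinol, here C7 with inversion, to give diol ester F1. Warming with PPTS (cat.) in benzene lactonises it onto O6 (the trans-fused 6,12-lactone being favoured over the cis-fused 8,12-isomer) and gives 23.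

Step 18. The alkylidene formed at C1 may fail to add to the hindered, electron-poor 2-formyl olefin, so that oligomerisation through the terminal olefin outruns ring closure. The fallback sets out from 27 and returns at 29; it moves the metathesis to the alcohol oxidation level. PPTS in wet acetone hydrolyses only the acetal to give silylated acyclic enal F2. NaBH4/CeCl3·7H2O (MeOH, −78 °C, Luche reduction) gives C14 allylic alcohol F3, whose hydroxyl-bearing, non-conjugated 1,1-disubstituted olefin is closed with the catalyst of step 18 to macrocyclic C14 alcohol F4. MnO2 (CH2Cl2) oxidises its only free alcohol to silylated macrocyclic enal F5, and HF·pyridine (THF, 0 °C) removes the silyl ether to give 29.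

Step 9. Facial control in the alkynyl transfer to the β,β-disubstituted enal may be poor with the bulky, functionalised alkynylzinc. The fallback sets out from 7 and 16 and returns at 19; it replaces reagent control by a kinetic resolution. The lithium acetylide of 16 (n-BuLi, THF, −78 °C) adds to 7 to give 17 together with 6-epi-enynol F6. NaAlH2(OCH2CH2OMe)2 as in step 10 gives 18 and 6-epi-bis-allylic alcohol F7. The epoxidation of step 11, stopped near half conversion, should then epoxidise only 18 at C7=C8, since that olefin is mismatched in F7, so 19 is separated from unchanged F7.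

Further compounds

F1 | step 13 | diol ester (ethyl 2-methylidene ester attached through C11 to C7; O6 and O8 free; otherwise as 19) | C=CCC/C(CO[Si](C)(C)C(C)(C)C)=C\[C@@H](O)[C@H](C(=C)C(=O)OCC)[C@H](O)[C@@H](OCc1ccc(OC)cc1)C(=C)C(OCC)OCC
F2 | step 18 | silylated acyclic enal (28 with the O15 TBS ether kept) | C=CCC/C(CO[Si](C)(C)C(C)(C)C)=C\[C@H]1OC(=O)C(=C)[C@@H]1[C@H](OC(=O)[C@H](C)CC)[C@@H](OC(C)=O)C(=C)C=O
F3 | step 18 | C14 allylic alcohol (F2 reduced at the aldehyde) | C=CCC/C(CO[Si](C)(C)C(C)(C)C)=C\[C@H]1OC(=O)C(=C)[C@@H]1[C@H](OC(=O)[C@H](C)CC)[C@@H](OC(C)=O)C(=C)CO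
F4 | step 18 | macrocyclic C14 alcohol (O15 TBS ether of 14-dihydro-29) | OC/C1=C/CC/C(CO[Si](C)(C)C(C)(C)C)=C\[C@H]2OC(=O)C(=C)[C@@H]2[C@H](OC(=O)[C@H](C)CC)[C@H]1OC(C)=O
F5 | step 18 | silylated macrocyclic enal (O15 TBS ether of 29) | O=C/C1=C/CC/C(CO[Si](C)(C)C(C)(C)C)=C\[C@H]2OC(=O)C(=C)[C@@H]2[C@H](OC(=O)[C@H](C)CC)[C@H]1OC(C)=O
F6 | step 9 | 6-epi-enynol (C6 epimer of 17; 6S,9R) | C=CCC/C(CO[Si](C)(C)C(C)(C)C)=C\[C@H](O)C#C[C@@H](OCc1ccc(OC)cc1)C(=C)C(OCC)OCC
F7 | step 9 | 6-epi-bis-allylic alcohol (C6 epimer of 18; 6R,9R) | C=CCC/C(CO[Si](C)(C)C(C)(C)C)=C\[C@H](O)/C=C/[C@@H](OCc1ccc(OC)cc1)C(=C)C(OCC)OCC
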